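The plan rests on cutting ring C at the O1–C8a aryl ether bond. O1 is at the same time the hydroxyl oxygen of the C2 benzylic carbinol, so an intramolecular palladium-catalysed etherification onto the brominated C8a of ring A closes ring C in one operation without touching the C2–O bond or its (S) configuration. The precursor is an (S,S)-1,3-diol: ring A carries bromine at C8a between the carbinol chain and the C8 prenyl group, O7 is a methoxymethyl ether and the ring B side-chain carbinol a silyl ether. The diol comes from a 1,3-diketone by asymmetric transfer hydrogenation; C4 is reoxidised after ring closure.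

Key step: step 13

Remark: the (S,S) antipode of the TsDPEN ligand is taken, because it gives the (S) carbinol at C2; the configuration at C4 is of no consequence, since C4 becomes a ketone again.
Remark: 3-bromo-4-iodophenol and 4-bromo-2-iodophenol are taken as purchasable; their iodine atoms mark the two carbons that are metalated by halogen–magnesium exchange, so neither position depends on competing directing effects.

Step 1
Reactants: 1 3-bromo-4-iodophenol
Product: 2 2-bromo-1-iodo-4-(methoxymethoxy)benzene
Conditions: NaH, MOMCl, DMF, 0 °C to rt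
Reagents that add atoms: chloromethyl methyl ether, COCCl
Why: Williamson-type O-alkylation of the sodium phenoxide installs the methoxymethyl acetal, which directs the next metalation and should survive every basic and organometallic step that follows.

Step 2
Reactants: 2 2-bromo-1-iodo-4-(methoxymethoxy)benzene
Product: 4 2-bromo-1-iodo-4-(methoxymethoxy)-3-(3-methylbut-2-en-1-yl)benzene, via aryllithium 3 (not isolated)
Conditions: LiN(iPr)2, THF, −78 °C; then CuBr·SMe2 (10 mol%), prenyl bromide, −78 to −40 °C
Reagents that add atoms: 1-bromo-3-methylbut-2-ene (prenyl bromide), CC(C)=CCBr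
Why: Directed ortho-metalation removes the ring proton flanked by bromine and the acetal oxygen (the most acidic one, as in 3-bromoanisole chemistry), and copper-catalysed allylic substitution of the hindered aryl nucleophile should occur at the primary carbon of prenyl bromide (SN2) while the cold aryllithium still holds its bromine.

Step 3
Reactants: 4 2-bromo-1-iodo-4-(methoxymethoxy)-3-(3-methylbut-2-en-1-yl)benzene
Product: 6 1-[2-bromo-4-(methoxymethoxy)-3-(3-methylbut-2-en-1-yl)phenyl]ethan-1-one, via arylmagnesium chloride 5 (not isolated)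
Conditions: iPrMgCl·LiCl, THF, −40 °C; then MeC(O)N(OMe)Me, −40 to 0 °C; aq. NH4Cl
Reagents that add atoms: N-methoxy-N-methylacetamide, CC(=O)N(C)OC
Why: Iodine–magnesium exchange is far faster at C–I than at C–Br, and the arylmagnesium adds once to the amide (Weinreb ketone synthesis), the chelated adduct releasing the methyl ketone only on work-up.

Step 4
Reactants: 7 4-bromo-2-iodophenol
Product: 8 4-bromo-2-iodo-1-[(2-methylbut-3-yn-2-yl)oxy]benzene
Conditions: 3-chloro-3-methylbut-1-yne, DBU, CuCl2 (1 mol%), MeCN, 0 °C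
Reagents that add atoms: 3-chloro-3-methylbut-1-yne, C#CC(C)(C)Cl
Why: Copper-catalysed O-propargylation of the phenol with the tertiary propargylic chloride should give the 1,1-dimethylpropargyl aryl ether at a temperature too low for any coupling at the aryl iodide.

Step 5
Reactants: 8 4-bromo-2-iodo-1-[(2-methylbut-3-yn-2-yl)oxy]benzene
Product: 9 6-bromo-8-iodo-2,2-dimethyl-2H-chromene
Conditions: N,N-diethylaniline, 185 °C
Reagents that add atoms: none
Why: Thermal aromatic propargyl Claisen rearrangement to the only free ortho carbon, then enolisation, 1,5-hydrogen shift and oxa-6π electrocyclisation, should build the 2,2-dimethyl-2H-chromene with iodine left at C8 and bromine at C6.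

Step 6
Reactants: 9 6-bromo-8-iodo-2,2-dimethyl-2H-chromene; 10 methyl (2R)-oxirane-2-carboxylate (methyl (R)-glycidate)
Product: 12 methyl (2R)-3-(6-bromo-2,2-dimethyl-2H-chromen-8-yl)-2-hydroxypropanoate, via chromenylmagnesium chloride 11 (not isolated)
Conditions: iPrMgCl·LiCl, THF, −20 °C; then CuI (10 mol%), 10, −40 to −20 °C; aq. NH4Cl
Reagents that add atoms: none
Why: Iodine–magnesium exchange is selective for the C8 iodide over the C6 bromide, and copper-catalysed SN2 opening of the epoxide at its CH2 terminus should outrun carbonyl addition at −40 °C; the carbinol centre is carried over unchanged from the glycidate, whose C2–O bond is not broken, so it is (R).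

Step 7
Reactants: 12 methyl (2R)-3-(6-bromo-2,2-dimethyl-2H-chromen-8-yl)-2-hydroxypropanoate
Product: 13 methyl (2R)-3-(6-bromo-2,2-dimethyl-2H-chromen-8-yl)-2-[(tert-butyldimethylsilyl)oxy]propanoate
Conditions: TBSCl, imidazole, DMF, rt
Reagents that add atoms: tert-butyldimethylsilyl chloride, CC(C)(C)[Si](C)(C)Cl
Why: Imidazole-promoted silylation masks the secondary hydroxyl for the organometallic, reduction and oxidation steps ahead and leaves the stereocentre untouched.

Step 8
Reactants: 13 methyl (2R)-3-(6-bromo-2,2-dimethyl-2H-chromen-8-yl)-2-[(tert-butyldimethylsilyl)oxy]propanoate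
Product: 15 (3R)-4-(6-bromo-2,2-dimethyl-2H-chromen-8-yl)-3-[(tert-butyldimethylsilyl)oxy]butan-2-one, via Weinreb amide 14 (not isolated)
Conditions: MeNH(OMe)·HCl, iPrMgCl, THF, −20 °C; then MeMgBr, −20 to 0 °C; aq. NH4Cl
Reagents that add atoms: methylmagnesium bromide, C[Mg]Br; N,O-dimethylhydroxylamine hydrochloride, CNOC.Cl (its atoms stay in 14 only)
Why: Aminolysis of the ester by the magnesium amide gives the Weinreb amide, whose chelated adduct with MeMgBr collapses to the methyl ketone only on work-up (Weinreb ketone synthesis), so over-addition is avoided and the α-silyloxy centre stays (R).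

Step 9
Reactants: 15 (3R)-4-(6-bromo-2,2-dimethyl-2H-chromen-8-yl)-3-[(tert-butyldimethylsilyl)oxy]butan-2-one
Product: 16 tert-butyl{[(2R)-1-(6-bromo-2,2-dimethyl-2H-chromen-8-yl)-3-methylbut-3-en-2-yl]oxy}dimethylsilane
Conditions: Ph3PCH3Br, KOtBu, THF, 0 °C
Reagents that add atoms: methyltriphenylphosphonium bromide, C[P+](c1ccccc1)(c1ccccc1)c1ccccc1.[Br-]
Why: Wittig methylenation of the methyl ketone turns the acetyl group into the isopropenyl group; the preformed ylide is used without excess base so that the α-silyloxy centre is not enolised.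

Step 10
Reactants: 16 tert-butyl{[(2R)-1-(6-bromo-2,2-dimethyl-2H-chromen-8-yl)-3-methylbut-3-en-2-yl]oxy}dimethylsilane
Product: 18 methyl 8-{(2R)-2-[(tert-butyldimethylsilyl)oxy]-3-methylbut-3-en-1-yl}-2,2-dimethyl-2H-chromene-6-carboxylate, via aryllithium 17 (not isolated)
Conditions: n-BuLi, THF, −78 °C; then cannula into ClCO2Me, THF, −78 °C
Reagents that add atoms: methyl chloroformate, COC(=O)Cl
Why: Bromine–lithium exchange at −78 °C is faster than any deprotonation, and inverse addition of the aryllithium to excess chloroformate (acylation of an organolithium) should give the ester without ketone formation.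

Step 11
Reactants: 6 1-[2-bromo-4-(methoxymethoxy)-3-(3-methylbut-2-en-1-yl)phenyl]ethan-1-one; 18 methyl 8-{(2R)-2-[(tert-butyldimethylsilyl)oxy]-3-methylbut-3-en-1-yl}-2,2-dimethyl-2H-chromene-6-carboxylate
Product: 19 1-[2-bromo-4-(methoxymethoxy)-3-(3-methylbut-2-en-1-yl)phenyl]-3-(8-{(2R)-2-[(tert-butyldimethylsilyl)oxy]-3-methylbut-3-en-1-yl}-2,2-dimethyl-2H-chromen-6-yl)propane-1,3-dione
Conditions: NaH, THF, 0 to 60 °C; aq. NH4Cl
Reagents that add atoms: none
Why: Crossed Claisen condensation: only ketone 6 can form an enolate, ester 18 has no α-hydrogen, and deprotonation of the 1,3-diketone drives the equilibrium, while the silyl ether, acetal, aryl bromide and alkenes are inert to NaH.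

Step 12
Reactants: 19 the 1,3-diketone
Product: 20 (1S,3S)-1-[2-bromo-4-(methoxymethoxy)-3-(3-methylbut-2-en-1-yl)phenyl]-3-(8-{(2R)-2-[(tert-butyldimethylsilyl)oxy]-3-methylbut-3-en-1-yl}-2,2-dimethyl-2H-chromen-6-yl)propane-1,3-diol
Conditions: RuCl[(S,S)-TsDPEN](p-cymene) (5 mol%), HCO2H/Et3N (5:2), CH2Cl2, 35 °C
Reagents that add atoms: none
Why: Noyori–Ikariya asymmetric transfer hydrogenation: the ruthenium hydride and the ligand N–H deliver hydride and proton to each aryl ketone through an outer-sphere six-membered transition state, and the (S,S) ligand steers addition to the face that gives the (S) carbinol at both carbons (catalyst control, anti-diol); only C2 has to be right, and alkenes, aryl bromide, acetal and silyl ether are not touched.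

Step 13
Reactants: 20 the (1S,3S)-diol
Product: 21 (2S,4S)-2-(8-{(2R)-2-[(tert-butyldimethylsilyl)oxy]-3-methylbut-3-en-1-yl}-2,2-dimethyl-2H-chromen-6-yl)-7-(methoxymethoxy)-8-(3-methylbut-2-en-1-yl)-3,4-dihydro-2H-chromen-4-ol
Conditions: Pd(OAc)2 (5 mol%), rac-2-(di-tert-butylphosphino)-1,1'-binaphthyl (7 mol%), Cs2CO3, toluene, 70 °C
Reagents that add atoms: none
Why: Zerovalent palladium, formed in the flask from Pd(OAc)2 and the electron-rich bulky monophosphine, inserts into the hindered C8a–Br bond; carbonate-assisted exchange of bromide for the C2 alkoxide gives a seven-membered aryl palladium alkoxide, and C–O reductive elimination forms O1–C8a. The closest known reaction type is the intramolecular Buchwald–Hartwig etherification of aryl bromides with pendant secondary alcohols to chromans, which is known to keep the carbinol configuration. Ring C closes in a formal 6-exo mode, the six-membered ring arising from the seven-membered palladacycle. No stereocentre is created: C2 keeps the (S) configuration set in step 12 because the C2–O bond is never broken, and C4 is a carbinol, so the base cannot start retro-oxa-Michael or dehydration chemistry. The step needs site selectivity between the two hydroxyls and reductive elimination faster than β-hydride elimination: the C4 hydroxyl can only form a five-membered chelate that would have to eliminate to a four-membered ring and holds its C4–H away from the metal, while the di-tert-butyl biaryl phosphine crowds palladium and speeds C–O reductive elimination from the C2 alkoxide. The C8 prenyl alkene cannot intercept the aryl palladium, since insertion would need a four-membered ring or a 5-endo closure.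

Step 14
Reactants: 21 the (2S,4S)-flavan-4-ol
Product: 22 (2S)-2-(8-{(2R)-2-[(tert-butyldimethylsilyl)oxy]-3-methylbut-3-en-1-yl}-2,2-dimethyl-2H-chromen-6-yl)-7-(methoxymethoxy)-8-(3-methylbut-2-en-1-yl)-2,3-dihydro-4H-chromen-4-one
Conditions: Dess–Martin periodinane, CH2Cl2, 0 °C to rt
Reagents that add atoms: none
Why: Dess–Martin oxidation of the benzylic C4 carbinol under near-neutral conditions should give the flavanone without base-induced ring opening at C2; the other oxygen functions are masked and the alkenes are inert.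

Step 15
Reactants: 22 the protected (2S)-flavanone
Product: 23 (2S)-7-hydroxy-2-{8-[(2R)-2-hydroxy-3-methylbut-3-en-1-yl]-2,2-dimethyl-2H-chromen-6-yl}-8-(3-methylbut-2-en-1-yl)-2,3-dihydro-4H-chromen-4-one (CNP0104040.1)
Conditions: HCl (3 M aq.), MeOH/THF, 40 °C
Reagents that add atoms: none
Why: Acid-catalysed methanolysis (acetal exchange and silyl ether solvolysis) cleaves the aryl methoxymethyl ether and the secondary silyl ether in one pot, under conditions commonly tolerated by ortho-prenyl phenols and 2H-chromenes; no stereocentre is involved.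

Compound list
1 | 3-bromo-4-iodophenol | Oc1ccc(I)c(Br)c1 | starting material
2 | 2-bromo-1-iodo-4-(methoxymethoxy)benzene | COCOc1ccc(I)c(Br)c1 | intermediate
3 | [2-bromo-3-iodo-6-(methoxymethoxy)phenyl]lithium | COCOc1ccc(I)c(Br)c1[Li] | intermediate (not isolated)
4 | 2-bromo-1-iodo-4-(methoxymethoxy)-3-(3-methylbut-2-en-1-yl)benzene | COCOc1ccc(I)c(Br)c1CC=C(C)C | intermediate
5 | [2-bromo-4-(methoxymethoxy)-3-(3-methylbut-2-en-1-yl)phenyl]magnesium chloride | COCOc1ccc([Mg]Cl)c(Br)c1CC=C(C)C | intermediate (not isolated)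
6 | 1-[2-bromo-4-(methoxymethoxy)-3-(3-methylbut-2-en-1-yl)phenyl]ethan-1-one | COCOc1ccc(C(C)=O)c(Br)c1CC=C(C)C | intermediate
7 | 4-bromo-2-iodophenol | Oc1ccc(Br)cc1I | starting material
8 | 4-bromo-2-iodo-1-[(2-methylbut-3-yn-2-yl)oxy]benzene | C#CC(C)(C)Oc1ccc(Br)cc1I | intermediate
9 | 6-bromo-8-iodo-2,2-dimethyl-2H-chromene | CC1(C)C=Cc2cc(Br)cc(I)c2O1 | intermediate
10 | methyl (2R)-oxirane-2-carboxylate (methyl (R)-glycidate) | COC(=O)[C@H]1CO1 | starting material
11 | (6-bromo-2,2-dimethyl-2H-chromen-8-yl)magnesium chloride | CC1(C)C=Cc2cc(Br)cc([Mg]Cl)c2O1 | intermediate (not isolated)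
12 | methyl (2R)-3-(6-bromo-2,2-dimethyl-2H-chromen-8-yl)-2-hydroxypropanoate | COC(=O)[C@H](O)Cc1cc(Br)cc2c1OC(C)(C)C=C2 | intermediate
13 | methyl (2R)-3-(6-bromo-2,2-dimethyl-2H-chromen-8-yl)-2-[(tert-butyldimethylsilyl)oxy]propanoate | COC(=O)[C@H](O[Si](C)(C)C(C)(C)C)Cc1cc(Br)cc2c1OC(C)(C)C=C2 | intermediate
14 | (2R)-3-(6-bromo-2,2-dimethyl-2H-chromen-8-yl)-2-[(tert-butyldimethylsilyl)oxy]-N-methoxy-N-methylpropanamide | CON(C)C(=O)[C@H](O[Si](C)(C)C(C)(C)C)Cc1cc(Br)cc2c1OC(C)(C)C=C2 | intermediate (not isolated)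
15 | (3R)-4-(6-bromo-2,2-dimethyl-2H-chromen-8-yl)-3-[(tert-butyldimethylsilyl)oxy]butan-2-one | CC(=O)[C@H](O[Si](C)(C)C(C)(C)C)Cc1cc(Br)cc2c1OC(C)(C)C=C2 | intermediate
16 | tert-butyl{[(2R)-1-(6-bromo-2,2-dimethyl-2H-chromen-8-yl)-3-methylbut-3-en-2-yl]oxy}dimethylsilane | C=C(C)[C@H](O[Si](C)(C)C(C)(C)C)Cc1cc(Br)cc2c1OC(C)(C)C=C2 | intermediate
17 | (8-{(2R)-2-[(tert-butyldimethylsilyl)oxy]-3-methylbut-3-en-1-yl}-2,2-dimethyl-2H-chromen-6-yl)lithium | C=C(C)[C@H](O[Si](C)(C)C(C)(C)C)Cc1cc([Li])cc2c1OC(C)(C)C=C2 | intermediate (not isolated)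
18 | methyl 8-{(2R)-2-[(tert-butyldimethylsilyl)oxy]-3-methylbut-3-en-1-yl}-2,2-dimethyl-2H-chromene-6-carboxylate | C=C(C)[C@H](O[Si](C)(C)C(C)(C)C)Cc1cc(C(=O)OC)cc2c1OC(C)(C)C=C2 | intermediate
19 | 1-[2-bromo-4-(methoxymethoxy)-3-(3-methylbut-2-en-1-yl)phenyl]-3-(8-{(2R)-2-[(tert-butyldimethylsilyl)oxy]-3-methylbut-3-en-1-yl}-2,2-dimethyl-2H-chromen-6-yl)propane-1,3-dione | C=C(C)[C@H](O[Si](C)(C)C(C)(C)C)Cc1cc(C(=O)CC(=O)c3ccc(OCOC)c(CC=C(C)C)c3Br)cc2c1OC(C)(C)C=C2 | intermediate
20 | (1S,3S)-1-[2-bromo-4-(methoxymethoxy)-3-(3-methylbut-2-en-1-yl)phenyl]-3-(8-{(2R)-2-[(tert-butyldimethylsilyl)oxy]-3-methylbut-3-en-1-yl}-2,2-dimethyl-2H-chromen-6-yl)propane-1,3-diol | C=C(C)[C@H](O[Si](C)(C)C(C)(C)C)Cc1cc([C@@H](O)C[C@H](O)c3ccc(OCOC)c(CC=C(C)C)c3Br)cc2c1OC(C)(C)C=C2 | intermediate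
21 | (2S,4S)-2-(8-{(2R)-2-[(tert-butyldimethylsilyl)oxy]-3-methylbut-3-en-1-yl}-2,2-dimethyl-2H-chromen-6-yl)-7-(methoxymethoxy)-8-(3-methylbut-2-en-1-yl)-3,4-dihydro-2H-chromen-4-ol | C=C(C)[C@H](O[Si](C)(C)C(C)(C)C)Cc1cc([C@@H]2C[C@H](O)c3ccc(OCOC)c(CC=C(C)C)c3O2)cc2c1OC(C)(C)C=C2 | intermediate
22 | (2S)-2-(8-{(2R)-2-[(tert-butyldimethylsilyl)oxy]-3-methylbut-3-en-1-yl}-2,2-dimethyl-2H-chromen-6-yl)-7-(methoxymethoxy)-8-(3-methylbut-2-en-1-yl)-2,3-dihydro-4H-chromen-4-one | C=C(C)[C@H](O[Si](C)(C)C(C)(C)C)Cc1cc([C@@H]2CC(=O)c3ccc(OCOC)c(CC=C(C)C)c3O2)cc2c1OC(C)(C)C=C2 | intermediate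
23 | (2S)-7-hydroxy-2-{8-[(2R)-2-hydroxy-3-methylbut-3-en-1-yl]-2,2-dimethyl-2H-chromen-6-yl}-8-(3-methylbut-2-en-1-yl)-2,3-dihydro-4H-chromen-4-one | C=C(C)[C@H](O)Cc1cc([C@@H]2CC(=O)c3ccc(O)c(CC=C(C)C)c3O2)cc2c1OC(C)(C)C=C2 | target

Total step count: 15
Longest linear sequence: 12 steps (steps 4 to 15, from 7 to 23); the ring A ketone 6 is made in 3 steps and joins at step 11.

Steps most likely to fail

1. Step 13. Insertion into the C8a–Br bond, which is flanked by the prenyl group and the carbinol chain, may be slow, and β-hydride elimination from the palladium C2 alkoxide may then compete with C–O reductive elimination, oxidising C2 and removing the halogen. The fallback sets out from 20 and comes back at 21, replacing the palladium cycle by an Ullmann closure on the more reactive iodide. Copper-catalysed aromatic Finkelstein exchange (CuI, NaI, trans-N,N'-dimethylcyclohexane-1,2-diamine, dioxane, 110 °C) should convert 20 into (1S,3S)-1-[2-iodo-4-(methoxymethoxy)-3-(3-methylbut-2-en-1-yl)phenyl]-3-(8-{(2R)-2-[(tert-butyldimethylsilyl)oxy]-3-methylbut-3-en-1-yl}-2,2-dimethyl-2H-chromen-6-yl)propane-1,3-diol F1. CuI with 3,4,7,8-tetramethyl-1,10-phenanthroline and Cs2CO3 in toluene at 110 °C should then join O1 to C8a and give 21. A copper alkoxide has no easy β-hydride path, and the C2–O bond again stays intact.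

2. Step 2. The ortho-bromo aryllithium may lose lithium bromide (aryne formation) if carbon–carbon bond formation is slow, and the prenyl group may be transferred with allylic transposition (attack at its tertiary terminus). The fallback sets out from 2 and comes back at 4. The same aryllithium is quenched at −78 °C with allyl bromide, a faster electrophile with no regiochemical ambiguity, to give 2-bromo-1-iodo-4-(methoxymethoxy)-3-(prop-2-en-1-yl)benzene F2. Olefin cross-metathesis with excess 2-methylbut-2-ene (second-generation Grubbs catalyst, CH2Cl2, 40 °C) should then turn the allyl group into the prenyl group of 4.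

3. Step 15. Under protic acid the freed C7 phenol may add to the protonated C8 prenyl alkene (chroman formation), or the allylic carbinol may ionise, before the acetal is fully cleaved. The fallback sets out from 22 and comes back at 23 through two orthogonal, non-protic operations. TMSOTf and 2,2'-bipyridyl in CH2Cl2 at 0 °C, then water, should cleave only the aryl methoxymethyl ether (through the aryl silyl ether) and give (2S)-2-(8-{(2R)-2-[(tert-butyldimethylsilyl)oxy]-3-methylbut-3-en-1-yl}-2,2-dimethyl-2H-chromen-6-yl)-7-hydroxy-8-(3-methylbut-2-en-1-yl)-2,3-dihydro-4H-chromen-4-one F3. HF·pyridine in THF/pyridine at 0 °C should then remove the silyl group and give 23.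

Further compounds
F1 | step 13 | (1S,3S)-1-[2-iodo-4-(methoxymethoxy)-3-(3-methylbut-2-en-1-yl)phenyl]-3-(8-{(2R)-2-[(tert-butyldimethylsilyl)oxy]-3-methylbut-3-en-1-yl}-2,2-dimethyl-2H-chromen-6-yl)propane-1,3-diol | C=C(C)[C@H](O[Si](C)(C)C(C)(C)C)Cc1cc([C@@H](O)C[C@H](O)c3ccc(OCOC)c(CC=C(C)C)c3I)cc2c1OC(C)(C)C=C2
F2 | step 2 | 2-bromo-1-iodo-4-(methoxymethoxy)-3-(prop-2-en-1-yl)benzene | COCOc1ccc(I)c(Br)c1CC=C
F3 | step 15 | (2S)-2-(8-{(2R)-2-[(tert-butyldimethylsilyl)oxy]-3-methylbut-3-en-1-yl}-2,2-dimethyl-2H-chromen-6-yl)-7-hydroxy-8-(3-methylbut-2-en-1-yl)-2,3-dihydro-4H-chromen-4-one | C=C(C)[C@H](O[Si](C)(C)C(C)(C)C)Cc1cc([C@@H]2CC(=O)c3ccc(O)c(CC=C(C)C)c3O2)cc2c1OC(C)(C)C=C2
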